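**Retrosynthetic overview**
- Target ⇐ removal of two MOM ethers ⇐ C6 prenylation (Br→Li, prenyl bromide) of a (3R)-6-bromo-isoflavan.
- Ring C ether ⇐ (3R)-3-aryl-dihydrocoumarin by reduction of the lactone C2=O to CH2.
- Key disconnection: the C3–aryl bond, ring C and the stereocentre ⇐ α-diazo ketone, by Wolff 1,2-aryl shift (chromenyl moves from the acyl carbon to C3), capture of the ketene by the ring A phenol and enantioselective protonation.
- Diazo ketone ⇐ diazo transfer to a dihydrochalcone ⇐ Claisen–Schmidt union of a ring A salicylaldehyde with a ring B acetylchromene.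
- Ring order: ring B pyran first (propargyl ether Claisen on a resorcinol-derived ketone), ring A only functionalised, ring C last. All carbons come from resorcinol (twice), acetic acid, DMF, 3-chloro-3-methylbut-1-yne and prenyl bromide.

The TRIP enantiomer that gives the 3R-lactone in step 11 is chosen by trial.

**Route**

Step 1
Reactants: 1 resorcinol
Product: 3 2,4-dihydroxybenzaldehyde, via iminium chloride 2 (not isolated)
Conditions: POCl3, DMF, MeCN, −15 °C to rt; then H2O, 50 °C
Reagents that add atoms: N,N-dimethylformamide CN(C)C=O (formyl carbon); water O (carbonyl oxygen)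
Why: Vilsmeier–Haack formylation; the chloroiminium ion attacks the most nucleophilic carbon of resorcinol (para to one OH, ortho to the other) and iminium 2 is hydrolysed on work-up.

Step 2
Reactants: 3 2,4-dihydroxybenzaldehyde
Product: 4 5-bromo-2,4-dihydroxybenzaldehyde
Conditions: Br2 (1.0 equiv), AcOH, rt
Reagents that add atoms: bromine BrBr
Why: Electrophilic aromatic bromination goes to C5 (para to the 2-OH, ortho to the 4-OH) because C3 between the two oxygens is the more hindered site.

Step 3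
Reactants: 4 5-bromo-2,4-dihydroxybenzaldehyde
Product: 5 5-bromo-2-hydroxy-4-(methoxymethoxy)benzaldehyde
Conditions: MOMCl (1.05 equiv), K2CO3, acetone, 0 °C to rt
Reagents that add atoms: chloromethyl methyl ether COCCl
Why: Williamson-type O-alkylation is selective for the more acidic, unchelated 4-OH, since the 2-OH is tied up in a hydrogen bond to the formyl group.

Step 4
Reactants: 1 resorcinol; 6 acetic acid
Product: 7 1-(2,4-dihydroxyphenyl)ethanone
Conditions: ZnCl2, AcOH (neat), 140 °C
Reagents that add atoms: none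
Why: Nencki reaction (Friedel–Crafts acylation with acetic acid and ZnCl2) acylates resorcinol at C4.

Step 5
Reactants: 7 1-(2,4-dihydroxyphenyl)ethanone
Product: 8 1-[2-hydroxy-4-(methoxymethoxy)phenyl]ethanone
Conditions: MOMCl (1.05 equiv), K2CO3, acetone, 0 °C to rt
Reagents that add atoms: chloromethyl methyl ether COCCl
Why: Selective Williamson-type protection of the unchelated 4-OH leaves only the hydroxyl next to the acetyl group free, which fixes the later pyran regiochemistry.

Step 6
Reactants: 8 1-[2-hydroxy-4-(methoxymethoxy)phenyl]ethanone; 9 3-chloro-3-methylbut-1-yne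
Product: 10 1-[4-(methoxymethoxy)-2-[(2-methylbut-3-yn-2-yl)oxy]phenyl]ethanone
Conditions: K2CO3, KI, CuI (10 mol %), DMF, 65 °C
Reagents that add atoms: none
Why: Copper-assisted propargylic substitution (O-alkylation of the phenoxide by the tertiary propargylic chloride through a copper acetylide-derived electrophile).

Step 7
Reactants: 10 1-[4-(methoxymethoxy)-2-[(2-methylbut-3-yn-2-yl)oxy]phenyl]ethanone
Product: 11 1-[5-(methoxymethoxy)-2,2-dimethyl-2H-chromen-8-yl]ethanone
Conditions: N,N-diethylaniline, 160 °C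
Reagents that add atoms: none
Why: Aromatic propargyl Claisen rearrangement to the only free ortho carbon, then tautomerisation, 1,5-hydrogen shift and oxa-6π electrocyclisation give the 2,2-dimethyl-2H-chromene with its oxygen next to the acetyl-bearing carbon.

Step 8
Reactants: 5 5-bromo-2-hydroxy-4-(methoxymethoxy)benzaldehyde; 11 1-[5-(methoxymethoxy)-2,2-dimethyl-2H-chromen-8-yl]ethanone
Product: 12 (2E)-3-[5-bromo-2-hydroxy-4-(methoxymethoxy)phenyl]-1-[5-(methoxymethoxy)-2,2-dimethyl-2H-chromen-8-yl]prop-2-en-1-one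
Conditions: KOH (50% aq, 4 equiv), EtOH, rt, 48 h; then AcOH to pH 6
Reagents that add atoms: none
Why: Claisen–Schmidt condensation; only the methyl ketone can enolise and E1cB dehydration gives the E-enone.

Step 9
Reactants: 12 (2E)-3-[5-bromo-2-hydroxy-4-(methoxymethoxy)phenyl]-1-[5-(methoxymethoxy)-2,2-dimethyl-2H-chromen-8-yl]prop-2-en-1-one
Product: 13 3-[5-bromo-2-hydroxy-4-(methoxymethoxy)phenyl]-1-[5-(methoxymethoxy)-2,2-dimethyl-2H-chromen-8-yl]propan-1-one
Conditions: Cu(OAc)2·H2O (5 mol %), 1,2-bis(diphenylphosphino)benzene (5 mol %), (EtO)2MeSiH (3 equiv), t-BuOH (3 equiv), toluene, rt; then aq NH4F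
Reagents that add atoms: none
Why: Copper hydride-catalysed conjugate reduction (1,4-hydride addition, protonation of the copper enolate by t-BuOH) is selective for the enone over the chromene alkene, the aryl bromide and the ketone.

Step 10
Reactants: 13 3-[5-bromo-2-hydroxy-4-(methoxymethoxy)phenyl]-1-[5-(methoxymethoxy)-2,2-dimethyl-2H-chromen-8-yl]propan-1-one
Product: 15 3-[5-bromo-2-hydroxy-4-(methoxymethoxy)phenyl]-2-diazo-1-[5-(methoxymethoxy)-2,2-dimethyl-2H-chromen-8-yl]propan-1-one, via trifluoroacetyl ketone 14 (not isolated)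
Conditions: LiN(SiMe3)2 (2.3 equiv), THF, −78 °C; CF3CO2CH2CF3; aq HCl; then MsN3, Et3N, H2O, MeCN, rt
Reagents that add atoms: methanesulfonyl azide CS(=O)(=O)N=[N+]=[N-]; 2,2,2-trifluoroethyl trifluoroacetate O=C(OCC(F)(F)F)C(F)(F)F (its CF3CO group is carried only by 14)
Why: Detrifluoroacetylative diazo transfer (Danheiser variant of the Regitz diazo transfer): the enolate is C-trifluoroacetylated to 14, whose activated α-carbon takes the diazo group from the sulfonyl azide with loss of the trifluoroacetyl group.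

Step 11
Reactants: 15 3-[5-bromo-2-hydroxy-4-(methoxymethoxy)phenyl]-2-diazo-1-[5-(methoxymethoxy)-2,2-dimethyl-2H-chromen-8-yl]propan-1-one
Product: 18 (3R)-6-bromo-7-(methoxymethoxy)-3-[5-(methoxymethoxy)-2,2-dimethyl-2H-chromen-8-yl]-3,4-dihydro-2H-chromen-2-one, via ketene 16 (not isolated), via lactone enol 17 (not isolated)
Conditions: the appropriate enantiomer of 3,3'-bis(2,4,6-triisopropylphenyl)-1,1'-binaphthyl-2,2'-diyl hydrogen phosphate (TRIP, 10 mol %), 450 nm LEDs, 5 Å MS, toluene (0.01 M), −40 °C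
Reagents that add atoms: none
Why: Proposed new method: 450 nm excitation of the α-diazo ketone expels N2 with a Wolff 1,2-shift of the chromenyl group from the acyl carbon to the diazo carbon, giving aryl(benzyl)ketene 16; the ortho-phenol adds to the ketene carbonyl and closes ring C as the achiral lactone enol 17, and the chiral phosphoric acid, bound to 17 through P=O (to the enol OH) and P–OH (towards C3), relays the proton to one face of C3 so that the (3R)-lactone forms under catalyst control; the closest known reaction types are the catalytic enantioselective addition of alcohols and phenols to aryl alkyl ketenes and visible-light Wolff rearrangements with asymmetric ketene trapping, neither shown for intramolecular phenol capture to a 3-aryl-dihydrocoumarin.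

Step 12
Reactants: 18 (3R)-6-bromo-7-(methoxymethoxy)-3-[5-(methoxymethoxy)-2,2-dimethyl-2H-chromen-8-yl]-3,4-dihydro-2H-chromen-2-one
Product: 20 8-[(3R)-6-bromo-7-(methoxymethoxy)-3,4-dihydro-2H-chromen-3-yl]-5-(methoxymethoxy)-2,2-dimethyl-2H-chromene, via lactol 19 (not isolated)
Conditions: i-Bu2AlH (1.2 equiv), CH2Cl2, −78 °C; then Et3SiH (4 equiv), BF3·OEt2 (3 equiv), −78 to −30 °C
Reagents that add atoms: none
Why: Partial reduction of the aryl lactone stops at the aluminium lactolate of 19, which BF3·OEt2 ionises to the cyclic oxocarbenium ion that Et3SiH reduces (ionic hydrogenation), so C2 becomes CH2 and C3 is not touched.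

Step 13
Reactants: 20 8-[(3R)-6-bromo-7-(methoxymethoxy)-3,4-dihydro-2H-chromen-3-yl]-5-(methoxymethoxy)-2,2-dimethyl-2H-chromene; 21 1-bromo-3-methylbut-2-ene
Product: 23 5-(methoxymethoxy)-8-[(3R)-7-(methoxymethoxy)-6-(3-methylbut-2-en-1-yl)-3,4-dihydro-2H-chromen-3-yl]-2,2-dimethyl-2H-chromene, via aryllithium 22 (not isolated)
Conditions: n-BuLi (1.1 equiv), THF, −78 °C; then CuBr·SMe2 (10 mol %), 21, −78 to 0 °C
Reagents that add atoms: none
Why: Bromine–lithium exchange next to the OMOM group gives aryllithium 22, which undergoes copper-catalysed allylic substitution at the primary carbon of prenyl bromide (SN2) to install the linear prenyl group.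

Step 14
Reactants: 23 5-(methoxymethoxy)-8-[(3R)-7-(methoxymethoxy)-6-(3-methylbut-2-en-1-yl)-3,4-dihydro-2H-chromen-3-yl]-2,2-dimethyl-2H-chromene
Product: 24 8-[(3R)-7-hydroxy-6-(3-methylbut-2-en-1-yl)-3,4-dihydro-2H-chromen-3-yl]-2,2-dimethyl-2H-chromen-5-ol
Conditions: 3 M HCl (aq), MeOH, rt
Reagents that add atoms: none
Why: Acid-catalysed cleavage of both MOM acetals (transacetalisation to dimethoxymethane) under conditions mild enough to spare the prenyl group, the chromene and the C3 stereocentre.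

**Compound list**

1 | resorcinol (benzene-1,3-diol) | Oc1cccc(O)c1 | starting material
2 | [(2,4-dihydroxyphenyl)methylidene]dimethylazanium chloride | C[N+](C)=Cc1ccc(O)cc1O.[Cl-] | intermediate (not isolated)
3 | 2,4-dihydroxybenzaldehyde | O=Cc1ccc(O)cc1O | intermediate
4 | 5-bromo-2,4-dihydroxybenzaldehyde | O=Cc1cc(Br)c(O)cc1O | intermediate
5 | 5-bromo-2-hydroxy-4-(methoxymethoxy)benzaldehyde | O=Cc1cc(Br)c(OCOC)cc1O | intermediate
6 | acetic acid | CC(O)=O | starting material
7 | 1-(2,4-dihydroxyphenyl)ethanone | CC(=O)c1ccc(O)cc1O | intermediate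
8 | 1-[2-hydroxy-4-(methoxymethoxy)phenyl]ethanone | CC(=O)c1ccc(OCOC)cc1O | intermediate
9 | 3-chloro-3-methylbut-1-yne | CC(C)(Cl)C#C | starting material
10 | 1-[4-(methoxymethoxy)-2-[(2-methylbut-3-yn-2-yl)oxy]phenyl]ethanone | CC(=O)c1ccc(OCOC)cc1OC(C)(C)C#C | intermediate
11 | 1-[5-(methoxymethoxy)-2,2-dimethyl-2H-chromen-8-yl]ethanone | CC(=O)c1ccc(OCOC)c2C=CC(C)(C)Oc12 | intermediate
12 | (2E)-3-[5-bromo-2-hydroxy-4-(methoxymethoxy)phenyl]-1-[5-(methoxymethoxy)-2,2-dimethyl-2H-chromen-8-yl]prop-2-en-1-one | O=C(/C=C/c1cc(Br)c(OCOC)cc1O)c1ccc(OCOC)c2C=CC(C)(C)Oc12 | intermediate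
13 | 3-[5-bromo-2-hydroxy-4-(methoxymethoxy)phenyl]-1-[5-(methoxymethoxy)-2,2-dimethyl-2H-chromen-8-yl]propan-1-one | O=C(CCc1cc(Br)c(OCOC)cc1O)c1ccc(OCOC)c2C=CC(C)(C)Oc12 | intermediate
14 | 2-[5-bromo-2-hydroxy-4-(methoxymethoxy)benzyl]-4,4,4-trifluoro-1-[5-(methoxymethoxy)-2,2-dimethyl-2H-chromen-8-yl]butane-1,3-dione | O=C(C(Cc1cc(Br)c(OCOC)cc1O)C(=O)C(F)(F)F)c1ccc(OCOC)c2C=CC(C)(C)Oc12 | intermediate (not isolated)
15 | 3-[5-bromo-2-hydroxy-4-(methoxymethoxy)phenyl]-2-diazo-1-[5-(methoxymethoxy)-2,2-dimethyl-2H-chromen-8-yl]propan-1-one | O=C(C(=[N+]=[N-])Cc1cc(Br)c(OCOC)cc1O)c1ccc(OCOC)c2C=CC(C)(C)Oc12 | intermediate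
16 | 3-[5-bromo-2-hydroxy-4-(methoxymethoxy)phenyl]-2-[5-(methoxymethoxy)-2,2-dimethyl-2H-chromen-8-yl]prop-1-en-1-one (ketene) | O=C=C(Cc1cc(Br)c(OCOC)cc1O)c1ccc(OCOC)c2C=CC(C)(C)Oc12 | intermediate (not isolated)
17 | 6-bromo-7-(methoxymethoxy)-3-[5-(methoxymethoxy)-2,2-dimethyl-2H-chromen-8-yl]-4H-chromen-2-ol (lactone enol) | OC1=C(c2ccc(OCOC)c3C=CC(C)(C)Oc23)Cc2cc(Br)c(OCOC)cc2O1 | intermediate (not isolated)
18 | (3R)-6-bromo-7-(methoxymethoxy)-3-[5-(methoxymethoxy)-2,2-dimethyl-2H-chromen-8-yl]-3,4-dihydro-2H-chromen-2-one | Brc1cc2c(cc1OCOC)OC(=O)[C@@H](c1ccc(OCOC)c3c1OC(C)(C)C=C3)C2 | intermediate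
19 | (3R)-6-bromo-7-(methoxymethoxy)-3-[5-(methoxymethoxy)-2,2-dimethyl-2H-chromen-8-yl]-3,4-dihydro-2H-chromen-2-ol (both C2 epimers) | Brc1cc2c(cc1OCOC)OC(O)[C@@H](c1ccc(OCOC)c3c1OC(C)(C)C=C3)C2 | intermediate (not isolated)
20 | 8-[(3R)-6-bromo-7-(methoxymethoxy)-3,4-dihydro-2H-chromen-3-yl]-5-(methoxymethoxy)-2,2-dimethyl-2H-chromene | Brc1cc2c(cc1OCOC)OC[C@@H](c1ccc(OCOC)c3c1OC(C)(C)C=C3)C2 | intermediate
21 | 1-bromo-3-methylbut-2-ene (prenyl bromide) | CC(C)=CCBr | starting material
22 | {(3R)-7-(methoxymethoxy)-3-[5-(methoxymethoxy)-2,2-dimethyl-2H-chromen-8-yl]-3,4-dihydro-2H-chromen-6-yl}lithium | [Li]c1cc2c(cc1OCOC)OC[C@@H](c1ccc(OCOC)c3c1OC(C)(C)C=C3)C2 | intermediate (not isolated)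
23 | 5-(methoxymethoxy)-8-[(3R)-7-(methoxymethoxy)-6-(3-methylbut-2-en-1-yl)-3,4-dihydro-2H-chromen-3-yl]-2,2-dimethyl-2H-chromene | CC(C)=CCc1cc2c(cc1OCOC)OC[C@@H](c1ccc(OCOC)c3c1OC(C)(C)C=C3)C2 | intermediate
24 | 8-[(3R)-7-hydroxy-6-(3-methylbut-2-en-1-yl)-3,4-dihydro-2H-chromen-3-yl]-2,2-dimethyl-2H-chromen-5-ol | CC(C)=CCc1cc2c(cc1O)OC[C@@H](c1ccc(O)c3c1OC(C)(C)C=C3)C2 | target

**Step count and risks**

Total: 14 steps. Longest linear sequence: 11 steps (steps 4 to 7, then 8 to 14).

The step most likely to fail is step 11, the new one. The dangers are racemic background tautomerisation of the enol, O–H insertion of a carbene into the phenol (a 2-aroyl-2,3-dihydrobenzofuran) and acid-induced loss of the diazo group. The fallback uses known chemistry and sets out from 15. Irradiation at 450 nm without catalyst gives the racemic 6-bromo-7-(methoxymethoxy)-3-[5-(methoxymethoxy)-2,2-dimethyl-2H-chromen-8-yl]-3,4-dihydro-2H-chromen-2-one F1. LiN(SiMe3)2 and Me3SiCl in THF at −78 °C turn it into the cyclic silyl ketene acetal, trimethyl({6-bromo-7-(methoxymethoxy)-3-[5-(methoxymethoxy)-2,2-dimethyl-2H-chromen-8-yl]-4H-chromen-2-yl}oxy)silane F2. This is protonated enantioselectively with the stoichiometric Lewis-acid-assisted chiral Brønsted acid BINOL·SnCl4 in toluene at −78 °C, a method established for silyl enol ethers and ketene silyl acetals of α-aryl carbonyl compounds; the BINOL antipode used is the one that gives the 3R product. The route is rejoined at 18.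

Next is step 12. The risks are over-reduction to the diol, partial loss of MOM groups to BF3·OEt2, and erosion at C3 if the oxocarbenium ion loses the C3 proton to an enol ether. The fallback sets out from 18. LiBH4 in THF at 0 °C opens the lactone to 4-bromo-2-{(2R)-3-hydroxy-2-[5-(methoxymethoxy)-2,2-dimethyl-2H-chromen-8-yl]propyl}-5-(methoxymethoxy)phenol F3. The ring is then closed by Mitsunobu etherification (PPh3, diisopropyl azodicarboxylate, THF, 0 °C) between the phenol and the primary alcohol, with no cationic intermediate, and the route is rejoined at 20.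

Third is step 6. The hydrogen-bonded, hindered phenol of 8 may be alkylated poorly by the tertiary chloride, which can instead eliminate to the enyne. The fallback sets out from 8 and builds the pyran directly with 3-methylbut-2-enal (CC(C)=CC=O), ethylenediammonium diacetate (10 mol %), xylene, 140 °C. This is a Knoevenagel-type C-alkylation at the carbon between the two oxygens, dehydration to an ortho-quinone methide and oxa-6π closure. It bypasses 10 and step 7 and rejoins the route at 11; no new compound is made on this path (entry F0).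

**Further compounds**

F1 | step 11 | rac-6-bromo-7-(methoxymethoxy)-3-[5-(methoxymethoxy)-2,2-dimethyl-2H-chromen-8-yl]-3,4-dihydro-2H-chromen-2-one | Brc1cc2c(cc1OCOC)OC(=O)C(c1ccc(OCOC)c3c1OC(C)(C)C=C3)C2
F2 | step 11 | trimethyl({6-bromo-7-(methoxymethoxy)-3-[5-(methoxymethoxy)-2,2-dimethyl-2H-chromen-8-yl]-4H-chromen-2-yl}oxy)silane | C[Si](C)(C)OC1=C(c2ccc(OCOC)c3C=CC(C)(C)Oc23)Cc2cc(Br)c(OCOC)cc2O1
F3 | step 12 | 4-bromo-2-{(2R)-3-hydroxy-2-[5-(methoxymethoxy)-2,2-dimethyl-2H-chromen-8-yl]propyl}-5-(methoxymethoxy)phenol | OC[C@@H](c1ccc(OCOC)c3c1OC(C)(C)C=C3)Cc1cc(Br)c(OCOC)cc1O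
F0 | step 6 | none | none
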